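**Assumption:** the SMILES is read literally: (7R,8R,8aR) core, and a (1E,3Z,5S)-3,5-dimethylhepta-1,3-dienyl side chain (3Z, not the 3E of sclerotiorin-type azaphilones).

**Abbreviations:** TBS = tert-butyldimethylsilyl; TIPS = triisopropylsilyl; TOM-Cl = [(triisopropylsilyl)oxy]methyl chloride. Isochromene numbering of the target (C1, O2, C3 … C8a) is used in the explanations.

## Retrosynthetic overview

1. The C8 acetate goes on last; the pyran ring is closed last, by 6-endo-dig hydroalkoxylation of the C1 hydroxyl onto an alkynyl enone (O2–C3 bond).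
2. The cyclohexenone ring comes from an α-ketol ring expansion of a 1-acetylcyclopent-2-en-1-ol: C8 shifts from C6 to the acetyl carbon, which becomes C7 with its OH and methyl.
3. That α-ketol comes from 1-ethoxyvinyllithium and a 3-alkynylcyclopentenone, itself made by alkynyl addition and oxidative 1,3-transposition of a trans-4-silyloxy-5-(silyloxymethyl)cyclopentenone.
4. The cyclopentenone comes from sodium cyclopentadienide by alkylation, singlet-oxygen cycloaddition and a desymmetrising Kornblum–DeLaMare rearrangement (sets C8 and C8a).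
5. The dienyne comes from (S)-2-methylbutan-1-ol by iodo-olefination (3Z) and Heck coupling (1E). Ring order: five-membered carbocycle (from cyclopentadienide), then six-membered ring (ring expansion), then pyran.

## Route

**Step 1**
Reactants: 1 (S)-2-methylbutan-1-ol
Product: 2 (S)-2-methylbutanal
Conditions: TEMPO (1 mol %), KBr (10 mol %), NaOCl (1.1 equiv), NaHCO3, CH2Cl2/H2O, 0 °C; dried CH2Cl2 solution used directly
Reagents that add atoms: none
Why: Anelli (oxoammonium) oxidation stops at the aldehyde and, buffered at 0 °C, does not epimerise the α-stereocentre, which becomes C5 of the side chain.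

**Step 2**
Reactants: 2 (S)-2-methylbutanal
Product: 3 (2Z,4S)-2-iodo-4-methylhex-2-ene
Conditions: EtPPh3I, n-BuLi, THF, 0 °C; I2, −78 °C; NaN(SiMe3)2, −78 to −20 °C; then 2, −78 °C to rt
Reagents that add atoms: ethyltriphenylphosphonium iodide (CC[P+](c1ccccc1)(c1ccccc1)c1ccccc1.[I-]); iodine (II)
Why: Stork–Zhao-type Wittig olefination with the α-iodo ylide Ph3P=C(I)CH3 gives the trisubstituted iodoalkene with iodine cis to the alkyl chain, which fixes the 3Z geometry of the side chain.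

**Step 3**
Reactants: 3 (2Z,4S)-2-iodo-4-methylhex-2-ene; 4 (but-3-en-1-yn-1-yl)trimethylsilane
Product: 5 trimethyl[(3E,5Z,7S)-5,7-dimethylnona-3,5-dien-1-yn-1-yl]silane
Conditions: Pd(OAc)2 (5 mol %), Bu4NCl, NaHCO3, DMF, rt to 40 °C, dark
Reagents that add atoms: none
Why: Heck reaction (Jeffery conditions): the alkenylpalladium from 3 keeps its geometry, adds to the unsubstituted vinyl terminus and syn β-hydride elimination gives the E alkene, while the silyl group blocks Sonogashira coupling and shields the alkyne from carbopalladation.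

**Step 4**
Reactants: 6 sodium cyclopentadienide (NaC5H5)
Product: 10 (4S,5R)-4-[(tert-butyldimethylsilyl)oxy]-5-{[(triisopropylsilyl)oxy]methyl}cyclopent-2-en-1-one, via 5-substituted cyclopentadiene 7 (not isolated), via meso endoperoxide 8 (not isolated), via hydroxy enone 9 (not isolated)
Conditions: TOM-Cl, THF, −55 °C; O2, tetraphenylporphyrin (cat.), hν, CH2Cl2, −78 °C; 9-O-acetylcupreidine or 9-O-acetylcupreine (10 mol %, pseudo-enantiomer giving (4S,5R)-9), −78 to −30 °C; then imidazole, TBSCl, 0 °C to rt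
Reagents that add atoms: [(triisopropylsilyl)oxy]methyl chloride, TOM-Cl (ClCO[Si](C(C)C)(C(C)C)C(C)C); dioxygen (O=O); tert-butyldimethylsilyl chloride (CC(C)(C)[Si](C)(C)Cl)
Why: Proposed new method: enantioselective Kornblum–DeLaMare desymmetrisation of a thermally labile 7-substituted 2,3-dioxabicyclo[2.2.1]hept-5-ene made and consumed below −30 °C; C-alkylation of cyclopentadienide and anti-facial singlet-oxygen [4+2] addition (before 1,5-hydrogen shifts set in) give meso peroxide 8 with the O–O bridge trans to CH2OTIPS, the bifunctional cinchona base then hydrogen-bonds one peroxide oxygen through its 6'-OH while its quinuclidine nitrogen removes one of the two enantiotopic bridgehead protons in an E2-type O–O cleavage, so that carbon becomes the ketone and the other keeps its oxygen as the C4 alkoxide (trans to C5, absolute configuration from the catalyst), and silylation in the same flask protects the sensitive γ-hydroxy enone; closest known reaction type: amine-catalysed Kornblum–DeLaMare rearrangement of bicyclic endoperoxides (achiral base on cyclopentadiene endoperoxide, chiral cinchona bases on isolable meso endoperoxides of six- to eight-membered dienes).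

**Step 5**
Reactants: 5 trimethyl[(3E,5Z,7S)-5,7-dimethylnona-3,5-dien-1-yn-1-yl]silane; 10 (4S,5R)-4-(TBSO)-5-(TIPSOCH2)cyclopent-2-en-1-one
Product: 12 (1S,4S,5R)-4-[(tert-butyldimethylsilyl)oxy]-1-[(3E,5Z,7S)-5,7-dimethylnona-3,5-dien-1-yn-1-yl]-5-{[(triisopropylsilyl)oxy]methyl}cyclopent-2-en-1-ol, via lithium acetylide 11 (not isolated)
Conditions: 5, MeLi·LiBr, THF, 0 °C to rt; then 10, −78 °C; H2O
Reagents that add atoms: none
Why: Desilylative lithiation of the alkynylsilane and 1,2-addition of the lithium acetylide to the enone carbonyl, mainly anti to the neighbouring CH2OTIPS group; the new carbinol centre is erased in step 6, so its configuration does not matter.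

**Step 6**
Reactants: 12 (1S,4S,5R)-1-alkynyl-4-(TBSO)-5-(TIPSOCH2)cyclopent-2-en-1-ol
Product: 13 (4R,5R)-5-[(tert-butyldimethylsilyl)oxy]-3-[(3E,5Z,7S)-5,7-dimethylnona-3,5-dien-1-yn-1-yl]-4-{[(triisopropylsilyl)oxy]methyl}cyclopent-2-en-1-one
Conditions: pyridinium chlorochromate [C5H5NH][CrO3Cl] (2.5 equiv), 4 Å molecular sieves, CH2Cl2, rt
Reagents that add atoms: pyridinium chlorochromate ([O-][Cr](=O)(=O)Cl.c1cc[nH+]cc1)
Why: Dauben–Babler oxidative 1,3-transposition: the tertiary allylic chromate ester shifts to the secondary allylic carbon next to C–OTBS and is oxidised there, which puts the carbonyl on the future C6 and leaves the alkynyl group on the future C4a without touching the two stereocentres.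

**Step 7**
Reactants: 13 (4R,5R)-3-alkynyl-5-(TBSO)-4-(TIPSOCH2)cyclopent-2-en-1-one; 14 ethyl vinyl ether
Product: 17 1-[(1S,4R,5R)-5-[(tert-butyldimethylsilyl)oxy]-3-[(3E,5Z,7S)-5,7-dimethylnona-3,5-dien-1-yn-1-yl]-1-hydroxy-4-{[(triisopropylsilyl)oxy]methyl}cyclopent-2-en-1-yl]ethan-1-one, via 1-ethoxyvinyllithium 15 (not isolated), via enol ether carbinol 16 (not isolated)
Conditions: 14, t-BuLi, THF, −78 to 0 °C; then 13, −78 °C; 0.5 M HCl, THF, 0 °C, 15 min
Reagents that add atoms: water (O)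
Why: Acyl-anion-equivalent addition: the hard vinyllithium adds 1,2 to the ketone anti to the adjacent OTBS group, giving the tertiary carbinol with OH cis to OTBS, and brief mild acid hydrolyses the enol ether to the methyl ketone (the α-acyl carbinol does not ionise; any C1 epimer is removed here).

**Step 8**
Reactants: 17 1-acetylcyclopent-2-en-1-ol (1S,4R,5R)
Product: 18 (4R,5R,6R)-5-[(tert-butyldimethylsilyl)oxy]-3-[(3E,5Z,7S)-5,7-dimethylnona-3,5-dien-1-yn-1-yl]-6-hydroxy-6-methyl-4-{[(triisopropylsilyl)oxy]methyl}cyclohex-2-en-1-one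
Conditions: Al(OtBu)3 (1.2 equiv), toluene, 80 °C; then H2O
Reagents that add atoms: none
Why: α-Ketol (acyloin) rearrangement with ring expansion, as in steroid D-homoannulation: in the aluminium chelate the tertiary alkoxide and the acetyl C=O are syn-periplanar, the OTBS-bearing ring carbon migrates with retention to the acetyl carbon, which becomes C6 of 18 (C7 of the target) with its hydroxyl cis to the silyloxy group, while the old carbinol carbon becomes the enone carbonyl; the shift is reversible and the conjugated six-membered ynenone is the thermodynamic sink, and an initial vinyl shift followed by a methyl shift would lead to the same compound.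

**Step 9**
Reactants: 18 (4R,5R,6R)-3-alkynyl-5-(TBSO)-6-hydroxy-6-methyl-4-(TIPSOCH2)cyclohex-2-en-1-one
Product: 19 (4R,5R,6R)-3-[(3E,5Z,7S)-5,7-dimethylnona-3,5-dien-1-yn-1-yl]-5,6-dihydroxy-4-(hydroxymethyl)-6-methylcyclohex-2-en-1-one
Conditions: Bu4NF (3 equiv), AcOH (3 equiv), THF, rt
Reagents that add atoms: none
Why: Fluoride cleavage of both silyl ethers; acetic acid buffering avoids retro-aldol or elimination chemistry of the β-hydroxy ketone, and no stereocentre is touched.

**Step 10**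
Reactants: 19 (4R,5R,6R)-triol ynenone
Product: 21 (7R,8R,8aR)-3-[(1E,3Z,5S)-3,5-dimethylhepta-1,3-dien-1-yl]-7-hydroxy-7-methyl-6-oxo-6,7,8,8a-tetrahydro-1H-isochromen-8-yl acetate, via diol 20 (not isolated)
Conditions: Ph3PAuNTf2 (2 mol %), CH2Cl2, 0 °C to rt; then pyridine, Ac2O (1.3 equiv), DMAP (cat.), 0 °C
Reagents that add atoms: acetic anhydride (CC(=O)OC(C)=O)
Why: Gold-catalysed 6-endo-dig hydroalkoxylation (cycloisomerisation): the primary hydroxyl attacks the alkyne carbon conjugated to the diene (better cation stabilisation; the other hydroxyls could only form bridged rings) and protodeauration gives the pyran dienol ether, after which the secondary C8 hydroxyl is acetylated selectively over the tertiary C7 hydroxyl.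

## Compound list

1 | (S)-2-methylbutan-1-ol | CC[C@H](C)CO | starting material
2 | (S)-2-methylbutanal | CC[C@H](C)C=O | intermediate
3 | (2Z,4S)-2-iodo-4-methylhex-2-ene | CC[C@H](C)/C=C(C)\I | intermediate
4 | (but-3-en-1-yn-1-yl)trimethylsilane | C=CC#C[Si](C)(C)C | starting material
5 | trimethyl[(3E,5Z,7S)-5,7-dimethylnona-3,5-dien-1-yn-1-yl]silane | CC[C@H](C)/C=C(C)\C=C\C#C[Si](C)(C)C | intermediate
6 | sodium cyclopentadienide | [Na+].[CH-]1C=CC=C1 | starting material
7 | 5-{[(triisopropylsilyl)oxy]methyl}cyclopenta-1,3-diene | C1=CC(CO[Si](C(C)C)(C(C)C)C(C)C)C=C1 | intermediate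
8 | meso-(1R,4S)-7-{[(triisopropylsilyl)oxy]methyl}-2,3-dioxabicyclo[2.2.1]hept-5-ene (CH2OTIPS syn to the C=C bridge) | [C@@H]1(CO[Si](C(C)C)(C(C)C)C(C)C)[C@@H]2C=C[C@H]1OO2 | intermediate
9 | (4S,5R)-4-hydroxy-5-{[(triisopropylsilyl)oxy]methyl}cyclopent-2-en-1-one | O=C1C=C[C@H](O)[C@H]1CO[Si](C(C)C)(C(C)C)C(C)C | intermediate
10 | (4S,5R)-4-[(tert-butyldimethylsilyl)oxy]-5-{[(triisopropylsilyl)oxy]methyl}cyclopent-2-en-1-one | O=C1C=C[C@H](O[Si](C)(C)C(C)(C)C)[C@H]1CO[Si](C(C)C)(C(C)C)C(C)C | intermediate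
11 | lithium (3E,5Z,7S)-5,7-dimethylnona-3,5-dien-1-yn-1-ide | CC[C@H](C)/C=C(C)\C=C\C#C[Li] | intermediate
12 | (1S,4S,5R)-4-[(tert-butyldimethylsilyl)oxy]-1-[(3E,5Z,7S)-5,7-dimethylnona-3,5-dien-1-yn-1-yl]-5-{[(triisopropylsilyl)oxy]methyl}cyclopent-2-en-1-ol | O[C@@]1(C#C/C=C/C(C)=C\[C@@H](C)CC)C=C[C@H](O[Si](C)(C)C(C)(C)C)[C@H]1CO[Si](C(C)C)(C(C)C)C(C)C | intermediate
13 | (4R,5R)-5-[(tert-butyldimethylsilyl)oxy]-3-[(3E,5Z,7S)-5,7-dimethylnona-3,5-dien-1-yn-1-yl]-4-{[(triisopropylsilyl)oxy]methyl}cyclopent-2-en-1-one | O=C1C=C(C#C/C=C/C(C)=C\[C@@H](C)CC)[C@H](CO[Si](C(C)C)(C(C)C)C(C)C)[C@H]1O[Si](C)(C)C(C)(C)C | intermediate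
14 | ethyl vinyl ether | C=COCC | starting material
15 | 1-ethoxyvinyllithium | [Li]C(=C)OCC | intermediate
16 | (1S,4R,5R)-5-[(tert-butyldimethylsilyl)oxy]-3-[(3E,5Z,7S)-5,7-dimethylnona-3,5-dien-1-yn-1-yl]-1-(1-ethoxyethenyl)-4-{[(triisopropylsilyl)oxy]methyl}cyclopent-2-en-1-ol | C=C(OCC)[C@]1(O)C=C(C#C/C=C/C(C)=C\[C@@H](C)CC)[C@H](CO[Si](C(C)C)(C(C)C)C(C)C)[C@H]1O[Si](C)(C)C(C)(C)C | intermediate
17 | 1-[(1S,4R,5R)-5-[(tert-butyldimethylsilyl)oxy]-3-[(3E,5Z,7S)-5,7-dimethylnona-3,5-dien-1-yn-1-yl]-1-hydroxy-4-{[(triisopropylsilyl)oxy]methyl}cyclopent-2-en-1-yl]ethan-1-one | CC(=O)[C@]1(O)C=C(C#C/C=C/C(C)=C\[C@@H](C)CC)[C@H](CO[Si](C(C)C)(C(C)C)C(C)C)[C@H]1O[Si](C)(C)C(C)(C)C | intermediate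
18 | (4R,5R,6R)-5-[(tert-butyldimethylsilyl)oxy]-3-[(3E,5Z,7S)-5,7-dimethylnona-3,5-dien-1-yn-1-yl]-6-hydroxy-6-methyl-4-{[(triisopropylsilyl)oxy]methyl}cyclohex-2-en-1-one | O=C1C=C(C#C/C=C/C(C)=C\[C@@H](C)CC)[C@H](CO[Si](C(C)C)(C(C)C)C(C)C)[C@@H](O[Si](C)(C)C(C)(C)C)[C@@]1(C)O | intermediate
19 | (4R,5R,6R)-3-[(3E,5Z,7S)-5,7-dimethylnona-3,5-dien-1-yn-1-yl]-5,6-dihydroxy-4-(hydroxymethyl)-6-methylcyclohex-2-en-1-one | O=C1C=C(C#C/C=C/C(C)=C\[C@@H](C)CC)[C@H](CO)[C@@H](O)[C@@]1(C)O | intermediate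
20 | (7R,8R,8aR)-3-[(1E,3Z,5S)-3,5-dimethylhepta-1,3-dien-1-yl]-7,8-dihydroxy-7-methyl-1,7,8,8a-tetrahydro-6H-isochromen-6-one | CC[C@H](C)/C=C(C)\C=C\C1=CC2=CC(=O)[C@](C)(O)[C@H](O)[C@H]2CO1 | intermediate
21 | (7R,8R,8aR)-3-[(1E,3Z,5S)-3,5-dimethylhepta-1,3-dien-1-yl]-7-hydroxy-7-methyl-6-oxo-6,7,8,8a-tetrahydro-1H-isochromen-8-yl acetate | CC[C@H](C)/C=C(C)\C=C\C1=CC2=CC(=O)[C@](C)(O)[C@H](OC(C)=O)[C@H]2CO1 | target

## Step count and risks

Total step count: 10. Longest linear sequence: 9 steps (1 to 21 through steps 1, 2, 3, 5, 6, 7, 8, 9, 10); the branch from 6 is 7 steps.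

**Step 4 (the proposed new step).** The [2.2.1] endoperoxide may decompose or rearrange with low enantioselectivity before the chiral base acts. The fallback uses known chemistry, sets out from 6 and returns at 10. Alkylation and photooxygenation are run as before, but peroxide 8 is reduced at −78 °C with thiourea to the meso diol (1R,3S)-2-{[(triisopropylsilyl)oxy]methyl}cyclopent-4-ene-1,3-diol F1. Lipase-catalysed transesterification (Amano lipase PS, vinyl acetate; the enzyme is chosen so that the acetate lands on the carbinol that will become the ketone) desymmetrises it to the monoacetate (1R,4S,5R)-4-hydroxy-5-{[(triisopropylsilyl)oxy]methyl}cyclopent-2-en-1-yl acetate F2. Silylation (TBSCl, imidazole) gives (1R,4S,5S)-4-[(tert-butyldimethylsilyl)oxy]-5-{[(triisopropylsilyl)oxy]methyl}cyclopent-2-en-1-yl acetate F3, methanolysis (K2CO3, MeOH) gives the allylic alcohol (1R,4S,5S)-4-[(tert-butyldimethylsilyl)oxy]-5-{[(triisopropylsilyl)oxy]methyl}cyclopent-2-en-1-ol F4, and MnO2 oxidation gives 10.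

**Step 8.** The vinyl carbon may migrate faster than the silyloxy-bearing carbon, silyl transfer may interfere, or the chelate control of the new carbinol centre may erode at 80 °C. The fallback changes the order of events, sets out from 17 and returns at 20. Bu4NF/AcOH removes both silyl groups to give the triol 1-[(1S,4R,5R)-3-[(3E,5Z,7S)-5,7-dimethylnona-3,5-dien-1-yn-1-yl]-1,5-dihydroxy-4-(hydroxymethyl)cyclopent-2-en-1-yl]ethan-1-one F5. Ph3PAuNTf2 closes the pyran first, giving the cyclopenta[c]pyran α-ketol 1-[(6S,7R,7aR)-3-[(1E,3Z,5S)-3,5-dimethylhepta-1,3-dien-1-yl]-6,7-dihydroxy-1,6,7,7a-tetrahydrocyclopenta[c]pyran-6-yl]ethan-1-one F6. The α-ketol ring expansion (Al(OtBu)3, toluene, 60 °C) is then the last skeletal event; its product is a doubly vinylogous ester, so the driving force is larger and no silyl group can migrate. This gives 20, which is acetylated as in step 10.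

**Step 3.** The Heck coupling may give low conversion, alkyne insertion, or partial Z to E isomerisation. The fallback is a Negishi coupling, sets out from 3 and returns at 5. Iodine–lithium exchange (t-BuLi, Et2O, −78 °C) gives [(2E,4S)-4-methylhex-2-en-2-yl]lithium F7 with retention, and ZnBr2 converts it into bromo[(2Z,4S)-4-methylhex-2-en-2-yl]zinc F8. Pd(PPh3)4-catalysed coupling with (E)-1-chloro-4-(trimethylsilyl)but-1-en-3-yne F9 (one Sonogashira step from (E)-1,2-dichloroethene and ethynyltrimethylsilane with Pd(PPh3)4, CuI and n-BuNH2) gives 5.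

## Further compounds

F1 | step 4 | meso-(1R,3S)-2-{[(triisopropylsilyl)oxy]methyl}cyclopent-4-ene-1,3-diol (both hydroxyls trans to CH2OTIPS) | O[C@@H]1C=C[C@H](O)[C@H]1CO[Si](C(C)C)(C(C)C)C(C)C
F2 | step 4 | (1R,4S,5R)-4-hydroxy-5-{[(triisopropylsilyl)oxy]methyl}cyclopent-2-en-1-yl acetate | CC(=O)O[C@@H]1C=C[C@H](O)[C@H]1CO[Si](C(C)C)(C(C)C)C(C)C
F3 | step 4 | (1R,4S,5S)-4-[(tert-butyldimethylsilyl)oxy]-5-{[(triisopropylsilyl)oxy]methyl}cyclopent-2-en-1-yl acetate | CC(=O)O[C@@H]1C=C[C@H](O[Si](C)(C)C(C)(C)C)[C@H]1CO[Si](C(C)C)(C(C)C)C(C)C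
F4 | step 4 | (1R,4S,5S)-4-[(tert-butyldimethylsilyl)oxy]-5-{[(triisopropylsilyl)oxy]methyl}cyclopent-2-en-1-ol | O[C@@H]1C=C[C@H](O[Si](C)(C)C(C)(C)C)[C@H]1CO[Si](C(C)C)(C(C)C)C(C)C
F5 | step 8 | 1-[(1S,4R,5R)-3-[(3E,5Z,7S)-5,7-dimethylnona-3,5-dien-1-yn-1-yl]-1,5-dihydroxy-4-(hydroxymethyl)cyclopent-2-en-1-yl]ethan-1-one | CC(=O)[C@]1(O)C=C(C#C/C=C/C(C)=C\[C@@H](C)CC)[C@H](CO)[C@H]1O
F6 | step 8 | 1-[(6S,7R,7aR)-3-[(1E,3Z,5S)-3,5-dimethylhepta-1,3-dien-1-yl]-6,7-dihydroxy-1,6,7,7a-tetrahydrocyclopenta[c]pyran-6-yl]ethan-1-one | CC[C@H](C)/C=C(C)\C=C\C1=CC2=C[C@@](O)(C(C)=O)[C@H](O)[C@H]2CO1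
F7 | step 3 | [(2E,4S)-4-methylhex-2-en-2-yl]lithium | CC[C@H](C)/C=C(C)\[Li]
F8 | step 3 | bromo[(2Z,4S)-4-methylhex-2-en-2-yl]zinc | CC[C@H](C)/C=C(C)\[Zn]Br
F9 | step 3 | (E)-1-chloro-4-(trimethylsilyl)but-1-en-3-yne | Cl/C=C/C#C[Si](C)(C)C
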